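**Retrosynthetic overview**

1. Target ⇐ epoxidation of the C1=C10 olefin of the (4Z,1(10)E)-dienolide; the epoxide is the last ring.
2. Dienolide ⇐ one operation on an acyclic iodo-aldehyde: intramolecular Ni/Cr alkenylation closes C5–C6, and the C6 alkoxide then closes onto the C12 methyl ester, so the ten-membered ring and the α-methylene-γ-lactone form together.
3. Iodo-aldehyde ⇐ auxiliary-controlled syn aldol (C7–C8) of an itaconate-derived thioimide, then isovalerylation and thioimide → CHO.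
4. Aldol acceptor ⇐ asymmetric vinylogous Mukaiyama aldol (C2–C3) of (Z)-3-iodo-2-methylacrolein with the tiglic aldehyde dienol ether, then one-carbon extension (Wittig, hydroboration, oxidation).
5. Ring order: carbocycle + lactone (same flask) → epoxide.

Assumption: atom labels C1–C15 follow germacrane numbering (O6–C12 lactone, C13 = exocyclic CH2); catalyst preparation and work-ups are not counted as steps.

**Route**

Step 1
Reactants: 1 prop-2-yn-1-ol
Product: 3 (2Z)-3-iodo-2-methylprop-2-en-1-ol, via alkenylmagnesium alkoxide 2 (not isolated)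
Conditions: MeMgBr (2.5 equiv), CuI (10 mol %), THF, −10 °C → rt; then I2, −10 °C
Reagents that add atoms: methylmagnesium bromide, C[Mg]Br; iodine, II
Why: Copper-catalysed anti-carbomagnesiation of the propargylic alkoxide (chelation puts Mg cis to CH2O) followed by iodinolysis with retention gives the Z vinyl iodide that becomes the Z C4=C5 olefin.

Step 2
Reactants: 3 (2Z)-3-iodo-2-methylprop-2-en-1-ol
Product: 4 (2Z)-3-iodo-2-methylprop-2-enal
Conditions: activated MnO2 (10 equiv), CH2Cl2, rt, dark; used at once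
Reagents that add atoms: none
Why: Allylic alcohol oxidation on MnO2 is neutral, so the Z geometry is kept.

Step 3
Reactants: 5 (2E)-2-methylbut-2-enal (tiglic aldehyde)
Product: 6 tert-butyl(dimethyl){[(1E)-2-methylbuta-1,3-dien-1-yl]oxy}silane
Conditions: TBSOTf, Et3N, CH2Cl2, 0 °C → rt
Reagents that add atoms: tert-butyldimethylsilyl trifluoromethanesulfonate, CC(C)(C)[Si](C)(C)OS(=O)(=O)C(F)(F)F
Why: O-Silylation with γ-deprotonation (silyl dienol ether formation) turns the enal into the vinylogous nucleophile whose terminal CH2 becomes C2.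

Step 4
Reactants: 4 (2Z)-3-iodo-2-methylprop-2-enal; 6 tert-butyl(dimethyl){[(1E)-2-methylbuta-1,3-dien-1-yl]oxy}silane
Product: 7 (2E,5S,6Z)-5-hydroxy-7-iodo-2,6-dimethylhepta-2,6-dienal
Conditions: B-phenyl oxazaborolidinone from N-Ts-D-tryptophan (30 mol %), i-PrOH (1.1 equiv), EtCN, −78 °C; 4 in excess (1.5 equiv)
Reagents that add atoms: none
Why: Catalytic asymmetric vinylogous Mukaiyama aldol, in which the dienol ether attacks through its γ-carbon on the Si face of the boron-bound aldehyde (the indole shields the Re face), sets C3 as S and delivers the E enal.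

Step 5
Reactants: 7 (2E,5S,6Z)-5-hydroxy-7-iodo-2,6-dimethylhepta-2,6-dienal
Product: 8 (1Z,3S,5E)-1-iodo-2,6-dimethyl-7-oxohepta-1,5-dien-3-yl acetate
Conditions: Ac2O, pyridine, DMAP (cat.), CH2Cl2, 0 °C
Reagents that add atoms: acetic anhydride, CC(=O)OC(C)=O
Why: DMAP-catalysed acetylation installs the C3 acetate of the target, which is carried unchanged to the end.

Step 6
Reactants: 8 (1Z,3S,5E)-1-iodo-2,6-dimethyl-7-oxohepta-1,5-dien-3-yl acetate
Product: 9 (1Z,3S,5E)-1-iodo-2,6-dimethylocta-1,5,7-trien-3-yl acetate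
Conditions: Ph3PCH3Br, KHMDS, THF, −78 → 0 °C
Reagents that add atoms: methyltriphenylphosphonium bromide, C[P+](c1ccccc1)(c1ccccc1)c1ccccc1.[Br-]
Why: Wittig methylenation of the aldehyde, which is far faster than attack on the acetate, gives the 1,3-diene whose new terminal carbon is C8.

Step 7
Reactants: 9 (1Z,3S,5E)-1-iodo-2,6-dimethylocta-1,5,7-trien-3-yl acetate
Product: 11 (1Z,3S,5E)-8-hydroxy-1-iodo-2,6-dimethylocta-1,5-dien-3-yl acetate, via B-alkyl-9-BBN 10 (not isolated)
Conditions: 9-BBN (1.2 equiv), THF, 0 °C → rt; then 30 % H2O2, aq NaOAc, 0 °C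
Reagents that add atoms: hydrogen peroxide, OO
Why: Hydroboration–oxidation places boron anti-Markovnikov on the only monosubstituted olefin (the trisubstituted olefins and the vinyl iodide are inert to 9-BBN), and buffered oxidation spares the acetate.

Step 8
Reactants: 11 (1Z,3S,5E)-8-hydroxy-1-iodo-2,6-dimethylocta-1,5-dien-3-yl acetate
Product: 12 (1Z,3S,5E)-1-iodo-2,6-dimethyl-8-oxoocta-1,5-dien-3-yl acetate
Conditions: Dess–Martin periodinane, NaHCO3, CH2Cl2, 0 °C; used crude
Reagents that add atoms: none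
Why: Buffered Dess–Martin oxidation gives the β,γ-unsaturated aldehyde without moving the olefin into conjugation.

Step 9
Reactants: 13 dimethyl itaconate
Product: 14 3-(methoxycarbonyl)but-3-enoic acid
Conditions: LiOH·H2O (1.0 equiv), THF/H2O, 0 °C; then 1 M HCl
Reagents that add atoms: lithium hydroxide, [Li+].[OH-]
Why: Regioselective saponification works because the saturated ester is more electrophilic than the conjugated one, so the acrylate methyl ester (C12) is kept.

Step 10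
Reactants: 14 3-(methoxycarbonyl)but-3-enoic acid; 15 (4R)-4-benzyl-1,3-thiazolidine-2-thione
Product: 16 methyl 4-[(4R)-4-benzyl-2-thioxo-1,3-thiazolidin-3-yl]-2-methylidene-4-oxobutanoate
Conditions: DCC, DMAP (10 mol %), CH2Cl2, 0 °C → rt
Reagents that add atoms: none
Why: Steglich-type N-acylation attaches the chiral auxiliary to the carbonyl that will become C6.

Step 11
Reactants: 16 methyl 4-[(4R)-4-benzyl-2-thioxo-1,3-thiazolidin-3-yl]-2-methylidene-4-oxobutanoate; 12 (1Z,3S,5E)-1-iodo-2,6-dimethyl-8-oxoocta-1,5-dien-3-yl acetate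
Product: 18 methyl (3R,4S,6E,9S,10Z)-9-(acetyloxy)-3-{[(4R)-4-benzyl-2-thioxo-1,3-thiazolidin-3-yl]carbonyl}-4-hydroxy-11-iodo-6,10-dimethyl-2-methylideneundeca-6,10-dienoate, via titanium enolate 17 (not isolated)
Conditions: TiCl4 (1.05 equiv), i-Pr2NEt (1.1 equiv), NMP (1.0 equiv), CH2Cl2, −78 °C; then 12, −78 °C; cold quench
Reagents that add atoms: none
Why: Crimmins titanium aldol in the Evans-syn mode, in which the Z enolate reacts through a closed Zimmerman–Traxler transition state on the face away from the benzyl group, sets C7 (R) and C8 (S) with the syn relationship of the target.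

Step 12
Reactants: 18 (aldol adduct, name as above)
Product: 19 methyl (3R,4S,6E,9S,10Z)-9-(acetyloxy)-3-{[(4R)-4-benzyl-2-thioxo-1,3-thiazolidin-3-yl]carbonyl}-11-iodo-6,10-dimethyl-2-methylidene-4-[(3-methylbutanoyl)oxy]undeca-6,10-dienoate
Conditions: isovaleryl chloride, pyridine, DMAP (cat.), CH2Cl2, −20 °C
Reagents that add atoms: 3-methylbutanoyl chloride, CC(C)CC(=O)Cl
Why: Acylation of the secondary alcohol puts the C8 isovalerate in place before any C6 alkoxide exists, so that later only O6 can close onto C12.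

Step 13
Reactants: 19 (isovalerate, name as above)
Product: 20 methyl (3R,4S,6E,9S,10Z)-9-(acetyloxy)-3-formyl-11-iodo-6,10-dimethyl-2-methylidene-4-[(3-methylbutanoyl)oxy]undeca-6,10-dienoate
Conditions: DIBAL-H (1.1 equiv), CH2Cl2, −78 °C, 10 min; Rochelle salt; used at once
Reagents that add atoms: none
Why: The N-acylthiazolidinethione is a thione-activated amide that DIBAL-H reduces to a stable tetrahedral aluminate much faster than it touches O-esters, so work-up gives the aldehyde and returns the auxiliary.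

Step 14
Reactants: 20 (iodo-aldehyde, name as above)
Product: 22 (3aR,4S,6E,9S,10Z,11aR)-9-(acetyloxy)-6,10-dimethyl-3-methylidene-2-oxo-2,3,3a,4,5,8,9,11a-octahydrocyclodeca[b]furan-4-yl 3-methylbutanoate, via macrocyclic hydroxy ester 21 (not isolated)
Conditions: CrCl2 (8 equiv), NiCl2 (2 mol %), degassed DMSO, rt, 0.003 M (syringe pump); then 40 °C
Reagents that add atoms: none
Why: Nozaki–Hiyama–Kishi alkenylation closes the ten-membered ring at C5–C6 with retention of the Z olefin, Felkin–Anh attack anti to the C8 branch gives the 6R chromium alkoxide, and this alkoxide acylates itself on the neighbouring acrylate ester to give the trans-fused α-methylene-γ-lactone in the same flask.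

Step 15
Reactants: 22 (dienolide, name as above)
Product: 23 (1R,3S,4Z,6R,7R,8S,10R)-3-(acetyloxy)-1,10-epoxy-8-[(3-methylbutanoyl)oxy]germacra-4,11(13)-dien-12,6-olide
Conditions: m-CPBA (1.1 equiv), NaHCO3, CH2Cl2, 0 °C
Reagents that add atoms: 3-chloroperoxybenzoic acid, OOC(=O)c1cccc(Cl)c1
Why: Prilezhaev epoxidation takes the most electron-rich olefin (C4=C5 is flanked by two allylic esters, the acrylate is electron-poor) from its exposed outer face, as is usual for (E)-1(10)-germacranolides, giving the 1R,10R (1β,10α) epoxide.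

**Compound list**

1 | prop-2-yn-1-ol | C#CCO | starting material
2 | bromomagnesium (2Z)-3-(bromomagnesio)-2-methylprop-2-en-1-olate | Br[Mg]OC/C(C)=C\[Mg]Br | intermediate
3 | (2Z)-3-iodo-2-methylprop-2-en-1-ol | OC/C(C)=C\I | intermediate
4 | (2Z)-3-iodo-2-methylprop-2-enal | O=C/C(C)=C\I | intermediate
5 | (2E)-2-methylbut-2-enal | C/C=C(\C)C=O | starting material
6 | tert-butyl(dimethyl){[(1E)-2-methylbuta-1,3-dien-1-yl]oxy}silane | C=C/C(C)=C/O[Si](C)(C)C(C)(C)C | intermediate
7 | (2E,5S,6Z)-5-hydroxy-7-iodo-2,6-dimethylhepta-2,6-dienal | I/C=C(/C)[C@@H](O)C/C=C(\C)C=O | intermediate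
8 | (1Z,3S,5E)-1-iodo-2,6-dimethyl-7-oxohepta-1,5-dien-3-yl acetate | I/C=C(/C)[C@@H](OC(C)=O)C/C=C(\C)C=O | intermediate
9 | (1Z,3S,5E)-1-iodo-2,6-dimethylocta-1,5,7-trien-3-yl acetate | I/C=C(/C)[C@@H](OC(C)=O)C/C=C(\C)C=C | intermediate
10 | (1Z,3S,5E)-8-(9-borabicyclo[3.3.1]nonan-9-yl)-1-iodo-2,6-dimethylocta-1,5-dien-3-yl acetate | I/C=C(/C)[C@@H](OC(C)=O)C/C=C(\C)CCB1C2CCCC1CCC2 | intermediate
11 | (1Z,3S,5E)-8-hydroxy-1-iodo-2,6-dimethylocta-1,5-dien-3-yl acetate | I/C=C(/C)[C@@H](OC(C)=O)C/C=C(\C)CCO | intermediate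
12 | (1Z,3S,5E)-1-iodo-2,6-dimethyl-8-oxoocta-1,5-dien-3-yl acetate | I/C=C(/C)[C@@H](OC(C)=O)C/C=C(\C)CC=O | intermediate
13 | dimethyl itaconate (dimethyl 2-methylidenebutanedioate) | C=C(CC(=O)OC)C(=O)OC | starting material
14 | 3-(methoxycarbonyl)but-3-enoic acid | C=C(CC(=O)O)C(=O)OC | intermediate
15 | (4R)-4-benzyl-1,3-thiazolidine-2-thione | S=C1N[C@H](Cc2ccccc2)CS1 | starting material
16 | methyl 4-[(4R)-4-benzyl-2-thioxo-1,3-thiazolidin-3-yl]-2-methylidene-4-oxobutanoate | C=C(CC(=O)N1[C@H](Cc2ccccc2)CSC1=S)C(=O)OC | intermediate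
17 | methyl (3Z)-4-[(4R)-4-benzyl-2-thioxo-1,3-thiazolidin-3-yl]-2-methylidene-4-[(trichlorotitanio)oxy]but-3-enoate | C=C(/C=C(\O[Ti](Cl)(Cl)Cl)N1[C@H](Cc2ccccc2)CSC1=S)C(=O)OC | intermediate
18 | methyl (3R,4S,6E,9S,10Z)-9-(acetyloxy)-3-{[(4R)-4-benzyl-2-thioxo-1,3-thiazolidin-3-yl]carbonyl}-4-hydroxy-11-iodo-6,10-dimethyl-2-methylideneundeca-6,10-dienoate | I/C=C(/C)[C@@H](OC(C)=O)C/C=C(\C)C[C@H](O)[C@@H](C(=C)C(=O)OC)C(=O)N1[C@H](Cc2ccccc2)CSC1=S | intermediate
19 | methyl (3R,4S,6E,9S,10Z)-9-(acetyloxy)-3-{[(4R)-4-benzyl-2-thioxo-1,3-thiazolidin-3-yl]carbonyl}-11-iodo-6,10-dimethyl-2-methylidene-4-[(3-methylbutanoyl)oxy]undeca-6,10-dienoate | I/C=C(/C)[C@@H](OC(C)=O)C/C=C(\C)C[C@H](OC(=O)CC(C)C)[C@@H](C(=C)C(=O)OC)C(=O)N1[C@H](Cc2ccccc2)CSC1=S | intermediate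
20 | methyl (3R,4S,6E,9S,10Z)-9-(acetyloxy)-3-formyl-11-iodo-6,10-dimethyl-2-methylidene-4-[(3-methylbutanoyl)oxy]undeca-6,10-dienoate | I/C=C(/C)[C@@H](OC(C)=O)C/C=C(\C)C[C@H](OC(=O)CC(C)C)[C@@H](C(=C)C(=O)OC)C=O | intermediate
21 | methyl 2-[(1S,2R,3Z,5S,7E,10S)-5-(acetyloxy)-2-hydroxy-4,8-dimethyl-10-[(3-methylbutanoyl)oxy]cyclodeca-3,7-dien-1-yl]prop-2-enoate (formed as its Cr(III) alkoxide) | C=C(C(=O)OC)[C@H]1[C@H](O)/C=C(/C)[C@@H](OC(C)=O)C/C=C(\C)C[C@@H]1OC(=O)CC(C)C | intermediate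
22 | (3aR,4S,6E,9S,10Z,11aR)-9-(acetyloxy)-6,10-dimethyl-3-methylidene-2-oxo-2,3,3a,4,5,8,9,11a-octahydrocyclodeca[b]furan-4-yl 3-methylbutanoate | C=C1C(=O)O[C@@H]2/C=C(/C)[C@@H](OC(C)=O)C/C=C(\C)C[C@H](OC(=O)CC(C)C)[C@@H]12 | intermediate
23 | (1R,3S,4Z,6R,7R,8S,10R)-3-(acetyloxy)-1,10-epoxy-8-[(3-methylbutanoyl)oxy]germacra-4,11(13)-dien-12,6-olide | C=C1C(=O)O[C@@H]2/C=C(/C)[C@@H](OC(C)=O)C[C@H]3O[C@]3(C)C[C@H](OC(=O)CC(C)C)[C@@H]12 | target

**Step count and risks**

Total steps: 15. Longest linear sequence: 12 (1 → 3 → 4 → 7 → 8 → 9 → 11 → 12 → 18 → 19 → 20 → 22 → 23).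

Most likely to fail: steps 14, 13 and 15.

Step 14 (ring closure with lactonisation). Aldehyde 20 carries an acidic C7–H between the formyl and acrylate groups and a β-acyloxy group, so it may eliminate or epimerise before it cyclises. The C6 configuration also rests on a Felkin–Anh argument inside a forming medium ring, which is a prediction, not a precedent. The fallback sets out from 19 and closes the ring by acylation instead of carbonyl addition. Pyridine-2-thiol and Et3N displace the auxiliary to give methyl (3R,4S,6E,9S,10Z)-9-(acetyloxy)-11-iodo-6,10-dimethyl-2-methylidene-4-[(3-methylbutanoyl)oxy]-3-[(pyridin-2-ylsulfanyl)carbonyl]undeca-6,10-dienoate F1. Ni/Zr-mediated alkenyl iodide–thioester coupling (NiBr2(dtbbpy), Cp2ZrCl2, Zn, DMI, 0.003 M) then gives the macrocyclic Z-enone methyl 2-[(1R,3Z,5S,7E,10S)-5-(acetyloxy)-4,8-dimethyl-10-[(3-methylbutanoyl)oxy]-2-oxocyclodeca-3,7-dien-1-yl]prop-2-enoate F2, which must be kept neutral because C7 is now α to a ketone. Reagent-controlled 1,2-reduction ((R)-Me-CBS, catecholborane, −78 °C, alkenyl arm as the large group) gives the 6R borate, which lactonises on warming and comes back to the route at 22. This detour also removes the need for aldehyde 20.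

Step 13 (DIBAL-H in the presence of three esters). If the acetate, the isovalerate or the acrylate ester is attacked, C6 is brought in at the aldehyde oxidation level as an acetal, so no hydride is needed. This fallback sets out from 12 and comes back at 20. Methyl 4,4-dimethoxybut-2-ynoate F3 is made from commercial 3,3-dimethoxyprop-1-yne (n-BuLi, ClCO2Me). Its 1,4-hydroalumination (DIBAL-H, HMPA) and trapping with ICH2Bpin give methyl (2Z)-4,4-dimethoxy-2-[(4,4,5,5-tetramethyl-1,3,2-dioxaborolan-2-yl)methyl]but-2-enoate F4, with the acetal cis to the ester. Allylboration of 12 through a closed chair gives the anti adduct, which is the same C7/C8 relationship as the aldol: methyl (3R,4S,6E,9S,10Z)-9-(acetyloxy)-3-(dimethoxymethyl)-4-hydroxy-11-iodo-6,10-dimethyl-2-methylideneundeca-6,10-dienoate F5. Sc(OTf)3 at −78 °C provides the rate; facial control has to come from a BINOL-phosphoric acid catalyst, otherwise the two anti diastereomers are separated. Isovaleryl chloride/pyridine gives methyl (3R,4S,6E,9S,10Z)-9-(acetyloxy)-3-(dimethoxymethyl)-11-iodo-6,10-dimethyl-2-methylidene-4-[(3-methylbutanoyl)oxy]undeca-6,10-dienoate F6, and mild acetal hydrolysis (LiBF4, wet MeCN) gives 20.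

Step 15 (face selectivity of the epoxidation). If the peracid attacks the other face of C1=C10, the fallback sets out from 22 and uses the same facial preference in the opposite sense. NBS in aqueous DME at 0 °C gives the bromohydrin (3aR,4S,6R,7S,9S,10Z,11aR)-9-(acetyloxy)-7-bromo-6-hydroxy-6,10-dimethyl-3-methylidene-2-oxo-2,3,3a,4,5,6,7,8,9,11a-decahydrocyclodeca[b]furan-4-yl 3-methylbutanoate F7, with Br at C1 on the face the peracid prefers and OH at C10 anti to it. K2CO3 in MeCN closes the epoxide with inversion at C1, putting oxygen on the opposite face, and the route is rejoined at 23.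

**Further compounds**

F1 | step 14 | methyl (3R,4S,6E,9S,10Z)-9-(acetyloxy)-11-iodo-6,10-dimethyl-2-methylidene-4-[(3-methylbutanoyl)oxy]-3-[(pyridin-2-ylsulfanyl)carbonyl]undeca-6,10-dienoate | I/C=C(/C)[C@@H](OC(C)=O)C/C=C(\C)C[C@H](OC(=O)CC(C)C)[C@@H](C(=C)C(=O)OC)C(=O)Sc1ccccn1
F2 | step 14 | methyl 2-[(1R,3Z,5S,7E,10S)-5-(acetyloxy)-4,8-dimethyl-10-[(3-methylbutanoyl)oxy]-2-oxocyclodeca-3,7-dien-1-yl]prop-2-enoate | C=C(C(=O)OC)[C@H]1C(=O)/C=C(/C)[C@@H](OC(C)=O)C/C=C(\C)C[C@@H]1OC(=O)CC(C)C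
F3 | step 13 | methyl 4,4-dimethoxybut-2-ynoate | COC(OC)C#CC(=O)OC
F4 | step 13 | methyl (2Z)-4,4-dimethoxy-2-[(4,4,5,5-tetramethyl-1,3,2-dioxaborolan-2-yl)methyl]but-2-enoate | COC(OC)/C=C(/CB1OC(C)(C)C(C)(C)O1)C(=O)OC
F5 | step 13 | methyl (3R,4S,6E,9S,10Z)-9-(acetyloxy)-3-(dimethoxymethyl)-4-hydroxy-11-iodo-6,10-dimethyl-2-methylideneundeca-6,10-dienoate | I/C=C(/C)[C@@H](OC(C)=O)C/C=C(\C)C[C@H](O)[C@@H](C(=C)C(=O)OC)C(OC)OC
F6 | step 13 | methyl (3R,4S,6E,9S,10Z)-9-(acetyloxy)-3-(dimethoxymethyl)-11-iodo-6,10-dimethyl-2-methylidene-4-[(3-methylbutanoyl)oxy]undeca-6,10-dienoate | I/C=C(/C)[C@@H](OC(C)=O)C/C=C(\C)C[C@H](OC(=O)CC(C)C)[C@@H](C(=C)C(=O)OC)C(OC)OC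
F7 | step 15 | (3aR,4S,6R,7S,9S,10Z,11aR)-9-(acetyloxy)-7-bromo-6-hydroxy-6,10-dimethyl-3-methylidene-2-oxo-2,3,3a,4,5,6,7,8,9,11a-decahydrocyclodeca[b]furan-4-yl 3-methylbutanoate | C=C1C(=O)O[C@@H]2/C=C(/C)[C@@H](OC(C)=O)C[C@H](Br)[C@](C)(O)C[C@H](OC(=O)CC(C)C)[C@@H]12
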